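The flavanone is cut through ring C (the pyranone) at two bonds: C3–C4, between the methylene and the ketone carbon, and O1–C8a, between the ring oxygen and ring A. This leaves a three-atom C,O-dinucleophile O1–C2(H)(aryl)–C3 that already carries the stereocenter, and a ring A 2-fluorobenzoate as 1,3-dielectrophile. In the key step an enantiopure β-oxido alkyllithium, made by reductive lithiation of an (R)-chlorohydrin, is C-acylated by the ester and the alkoxide then displaces fluoride in an SNAr, closing ring C in one flask. The step exploits that C8a lies ortho to the C4 carbonyl, which only appears in the acylation and then activates C8a toward the alkoxide.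

Key step: step 9

Remark: the target is read as the (2S)-flavanone. The carbinol carbon keeps one spatial arrangement from 10 to 18; its descriptor changes from R (in 10) to S (in 15 to 18) only through the CIP priorities.

Step 1
Reactants: 1 2-bromo-3-hydroxy-4-methoxybenzaldehyde
Product: 2 2-bromo-4-methoxy-3-(methoxymethoxy)benzaldehyde
Conditions: MOMCl, i-Pr2NEt, CH2Cl2, 0 °C to rt
Reagents that add atoms: chloromethyl methyl ether (MOMCl), COCCl
Why: O-alkylation of the phenol (MOM ether formation) proceeds under mild base while the aldehyde and the aryl bromide stay untouched.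

Step 2
Reactants: 2 2-bromo-4-methoxy-3-(methoxymethoxy)benzaldehyde; 3 geranyl bromide
Product: 7 2-geranyl-4-methoxy-3-(methoxymethoxy)benzaldehyde, via lithium α-amino alkoxide 4 (not isolated), via aryllithium 5 (not isolated), via geranylated lithium α-amino alkoxide 6 (not isolated)
Conditions: N-methylpiperazine, n-BuLi, THF, −20 °C, then 2; n-BuLi, −78 °C; CuBr·SMe2 (20 mol %), 3, −78 to 0 °C; then H2O
Reagents that add atoms: none
Why: In situ protection of the aldehyde as a lithium α-amino alkoxide permits bromine–lithium exchange, and copper-catalysed SN2 allylic substitution of the primary allylic bromide by the aryllithium should give the linear product with the E geometry retained, the aldehyde being released on aqueous work-up.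

Step 3
Reactants: 7 2-geranyl-4-methoxy-3-(methoxymethoxy)benzaldehyde
Product: 8 racemic 2-chloro-1-[2-geranyl-4-methoxy-3-(methoxymethoxy)phenyl]ethanol
Conditions: ICH2Cl, MeLi·LiBr, THF, −78 °C; AcOH, −78 °C
Reagents that add atoms: chloroiodomethane, ClCI
Why: Chloromethyllithium formed by iodine–lithium exchange under Barbier conditions adds 1,2 to the aldehyde, and the cold acidic quench prevents closure to the epoxide; the new stereocenter forms racemic and is erased in step 4.

Step 4
Reactants: 8 racemic 2-chloro-1-[2-geranyl-4-methoxy-3-(methoxymethoxy)phenyl]ethanol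
Product: 9 2-chloro-1-[2-geranyl-4-methoxy-3-(methoxymethoxy)phenyl]ethanone
Conditions: Dess–Martin periodinane, CH2Cl2, 0 °C to rt
Reagents that add atoms: none
Why: Dess–Martin oxidation converts the secondary alcohol to the ketone under near-neutral conditions that spare the trisubstituted alkenes, the MOM ether and the primary chloride.

Step 5
Reactants: 9 2-chloro-1-[2-geranyl-4-methoxy-3-(methoxymethoxy)phenyl]ethanone
Product: 10 (1R)-2-chloro-1-[2-geranyl-4-methoxy-3-(methoxymethoxy)phenyl]ethanol
Conditions: Cp*RhCl[(S,S)-TsDPEN] (0.5 mol %), HCO2H/Et3N (5:2), EtOAc, rt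
Reagents that add atoms: none
Why: Asymmetric transfer hydrogenation (Noyori type) reduces only the ketone, and the (S,S)-ligand should deliver hydride to the face that gives the (R)-chlorohydrin, by analogy with 2-chloroacetophenone, so the stereocenter that becomes C2 is set under catalyst control.

Step 6
Reactants: 11 2,6-difluoro-4-methoxybenzoic acid
Product: 12 2-fluoro-6-hydroxy-4-methoxybenzoic acid
Conditions: NaOH, 1,3-dimethyl-2-imidazolidinone, 130 °C; then aq. HCl
Reagents that add atoms: sodium hydroxide, [Na+].[OH-]
Why: SNAr of one fluoride ortho to the carboxylate by hydroxide stops after the first substitution because the phenoxide formed deactivates the ring.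

Step 7
Reactants: 12 2-fluoro-6-hydroxy-4-methoxybenzoic acid
Product: 13 methyl 2-fluoro-6-hydroxy-4-methoxybenzoate
Conditions: MeI, KHCO3, DMF, rt
Reagents that add atoms: iodomethane, CI
Why: SN2 alkylation of the carboxylate with a weak base should leave the hydrogen-bonded phenol unalkylated.

Step 8
Reactants: 13 methyl 2-fluoro-6-hydroxy-4-methoxybenzoate
Product: 14 methyl 2-fluoro-4-methoxy-6-(methoxymethoxy)benzoate
Conditions: NaH, MOMCl, DMF, 0 °C to rt
Reagents that add atoms: chloromethyl methyl ether (MOMCl), COCCl
Why: O-alkylation of the sodium phenoxide (MOM ether formation) masks the future 5-hydroxyl so that the ester stays electrophilic and the ring stays open to SNAr.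

Step 9
Reactants: 10 (1R)-2-chloro-1-[2-geranyl-4-methoxy-3-(methoxymethoxy)phenyl]ethanol; 14 methyl 2-fluoro-4-methoxy-6-(methoxymethoxy)benzoate
Product: 17 (2S)-2-[2-geranyl-4-methoxy-3-(methoxymethoxy)phenyl]-7-methoxy-5-(methoxymethoxy)chroman-4-one, via β-oxido alkyllithium 15 (not isolated), via lithium aldolate 16 (not isolated)
Conditions: n-BuLi (1.0 equiv), THF, −78 °C; lithium 4,4'-di-tert-butylbiphenylide (LiDBB, 2.0 equiv), −78 °C; inverse addition to 14 (1.1 equiv), THF, −78 °C; DMPU, −78 to 0 °C; AcOH
Reagents that add atoms: none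
Why: Proposed new method: deprotonation of 10 and two-electron reductive lithiation of its C–Cl bond by LiDBB should give the β-oxido alkyllithium 15, a known class that resists loss of Li2O at −78 °C, whose carbon adds to the ester of 14 through a chelated tetrahedral intermediate that collapses to the ortho-fluoroaryl ketone 16 (C3–C4 bond); on warming with DMPU the lithium alkoxide of 16 attacks C8a, ortho to the new ketone, and expels fluoride through a Meisenheimer intermediate (O1–C8a bond). The closest known reactions are the trapping of β-oxido organolithiums by carbonyl electrophiles and the domino C-acylation/SNAr of ketone enolates or 1,3-dicarbonyl dianions with 2-fluorobenzoyl electrophiles that gives chromones; their union with an sp3 carbon–oxygen dianion to give a chromanone directly is new. Ring C is closed by the intramolecular SNAr, a 6-exo-trig addition–elimination at the arene carbon. No stereocenter is created: C2 comes from step 5 and keeps its configuration because none of its four bonds is made or broken. The step needs single acylation, which inverse addition to a slight excess of the non-enolisable ester at −78 °C should secure, and it needs the SNAr to outrun retro-aldol cleavage and E1cB dehydration of 16 and ring opening of 17, which the lithium counter-ion, the low temperature and a prompt AcOH quench should secure. The site of closure is fixed because 14 carries a single fluorine and the other ortho position is blocked as the MOM ether.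

Step 10
Reactants: 17 (2S)-2-[2-geranyl-4-methoxy-3-(methoxymethoxy)phenyl]-7-methoxy-5-(methoxymethoxy)chroman-4-one
Product: 18 (2S)-2-[2-geranyl-3-hydroxy-4-methoxyphenyl]-5-hydroxy-7-methoxychroman-4-one (CNP0130331.1)
Conditions: 3 M HCl, MeOH, rt to 40 °C
Reagents that add atoms: none
Why: Acid-catalysed acetal methanolysis removes both MOM ethers under conditions mild enough to leave the geranyl alkenes uncyclised and the C2 stereocenter intact, since flavanones do not epimerise in dilute acid.

Compound list
1 | 2-bromo-3-hydroxy-4-methoxybenzaldehyde | O=Cc1ccc(OC)c(O)c1Br | starting material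
2 | 2-bromo-4-methoxy-3-(methoxymethoxy)benzaldehyde | O=Cc1ccc(OC)c(OCOC)c1Br | intermediate
3 | geranyl bromide, (2E)-1-bromo-3,7-dimethylocta-2,6-diene | BrC/C=C(\C)CCC=C(C)C | starting material
4 | lithium [2-bromo-4-methoxy-3-(methoxymethoxy)phenyl](4-methylpiperazin-1-yl)methanolate | [Li+].[O-]C(N1CCN(C)CC1)c1ccc(OC)c(OCOC)c1Br | intermediate
5 | 2-lithio derivative of 4 (lithium in place of bromine) | [Li+].[O-]C(N1CCN(C)CC1)c1ccc(OC)c(OCOC)c1[Li] | intermediate
6 | lithium {2-[(2E)-3,7-dimethylocta-2,6-dien-1-yl]-4-methoxy-3-(methoxymethoxy)phenyl}(4-methylpiperazin-1-yl)methanolate | [Li+].[O-]C(N1CCN(C)CC1)c1ccc(OC)c(OCOC)c1C/C=C(\C)CCC=C(C)C | intermediate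
7 | 2-[(2E)-3,7-dimethylocta-2,6-dien-1-yl]-4-methoxy-3-(methoxymethoxy)benzaldehyde | O=Cc1ccc(OC)c(OCOC)c1C/C=C(\C)CCC=C(C)C | intermediate
8 | racemic 2-chloro-1-{2-[(2E)-3,7-dimethylocta-2,6-dien-1-yl]-4-methoxy-3-(methoxymethoxy)phenyl}ethan-1-ol | OC(CCl)c1ccc(OC)c(OCOC)c1C/C=C(\C)CCC=C(C)C | intermediate
9 | 2-chloro-1-{2-[(2E)-3,7-dimethylocta-2,6-dien-1-yl]-4-methoxy-3-(methoxymethoxy)phenyl}ethan-1-one | O=C(CCl)c1ccc(OC)c(OCOC)c1C/C=C(\C)CCC=C(C)C | intermediate
10 | (1R)-2-chloro-1-{2-[(2E)-3,7-dimethylocta-2,6-dien-1-yl]-4-methoxy-3-(methoxymethoxy)phenyl}ethan-1-ol | O[C@H](c1ccc(OC)c(OCOC)c1C/C=C(\C)CCC=C(C)C)CCl | intermediate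
11 | 2,6-difluoro-4-methoxybenzoic acid | O=C(O)c1c(F)cc(OC)cc1F | starting material
12 | 2-fluoro-6-hydroxy-4-methoxybenzoic acid | O=C(O)c1c(O)cc(OC)cc1F | intermediate
13 | methyl 2-fluoro-6-hydroxy-4-methoxybenzoate | COC(=O)c1c(O)cc(OC)cc1F | intermediate
14 | methyl 2-fluoro-4-methoxy-6-(methoxymethoxy)benzoate | COC(=O)c1c(OCOC)cc(OC)cc1F | intermediate
15 | O,C-dilithio derivative of 10 (lithium alkoxide, lithium in place of chlorine; same spatial arrangement at the carbinol carbon) | [Li]O[C@H](c1ccc(OC)c(OCOC)c1C/C=C(\C)CCC=C(C)C)C[Li] | intermediate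
16 | lithium (1S)-1-{2-[(2E)-3,7-dimethylocta-2,6-dien-1-yl]-4-methoxy-3-(methoxymethoxy)phenyl}-3-[2-fluoro-4-methoxy-6-(methoxymethoxy)phenyl]-3-oxopropan-1-olate | [Li]O[C@H](c1ccc(OC)c(OCOC)c1C/C=C(\C)CCC=C(C)C)CC(=O)c1c(OCOC)cc(OC)cc1F | intermediate
17 | (2S)-2-{2-[(2E)-3,7-dimethylocta-2,6-dien-1-yl]-4-methoxy-3-(methoxymethoxy)phenyl}-7-methoxy-5-(methoxymethoxy)-2,3-dihydro-4H-chromen-4-one | COc1cc(OCOC)c2c(c1)O[C@H](c1ccc(OC)c(OCOC)c1C/C=C(\C)CCC=C(C)C)CC2=O | intermediate
18 | (2S)-2-{2-[(2E)-3,7-dimethylocta-2,6-dien-1-yl]-3-hydroxy-4-methoxyphenyl}-5-hydroxy-7-methoxy-2,3-dihydro-4H-chromen-4-one | COc1cc(O)c2c(c1)O[C@H](c1ccc(OC)c(O)c1C/C=C(\C)CCC=C(C)C)CC2=O | target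

Total step count: 10. Longest linear sequence: 7 steps (steps 1, 2, 3, 4, 5, 9, 10).

Steps most likely to fail

Step 9. The dianion may lose lithium oxide by β-elimination before it is acylated, or a second equivalent may add to the ketone. The aldolate may also undergo retro-aldol cleavage or dehydration faster than the alkoxide displaces fluoride, which would erode the configuration at C2. The fallback uses known chemistry, sets out from aldehyde 7 and comes back at 17. Commercial 1-(2,6-dihydroxy-4-methoxyphenyl)ethanone F1 is mono-protected (MOMCl, i-Pr2NEt, CH2Cl2) to 1-[2-hydroxy-4-methoxy-6-(methoxymethoxy)phenyl]ethanone F2. Claisen–Schmidt condensation of F2 with 7 (KOH, EtOH, rt) should give the 2'-hydroxychalcone F3. NaOAc in refluxing EtOH should close F3 by intramolecular oxa-Michael addition to the racemic flavanone F4. Preparative HPLC on a chiral stationary phase then separates 17 from its (2R)-enantiomer F5, which is discarded. This fallback does not need compounds 8 to 16.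

Step 2. Masking of the aldehyde may be incomplete, so that the organolithium adds to the carbonyl group. The aryl nucleophile, hindered on both sides, may also attack the γ-carbon of the allylic bromide (SN2′) or scramble the alkene geometry. The fallback sets out from 2 and 3 and comes back at 7. Geranyl bromide 3 is converted with Bu3SnLi (THF, −78 °C) into tributyl(geranyl)stannane F6. A Stille coupling of F6 with aryl bromide 2, catalysed by the zerovalent palladium complex Pd(PPh3)4 (CsF, DMF, 90 °C), should join the two at the tin-bearing carbon without any protection of the aldehyde.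

Step 5. Facial discrimination by the catalyst may be insufficient on the ortho-substituted aryl ketone, and formate may displace the chloride. The fallback sets out from racemic 8 and comes back at 10, without steps 4 and 5. Kinetic resolution with Pseudomonas cepacia lipase and vinyl acetate (MTBE, 30 °C) should acylate the (S)-alcohol preferentially to the (1S)-acetate F7, by the usual size rule for secondary alcohols, and leave the (R)-alcohol 10 unreacted for separation by chromatography.

Further compounds
F1 | step 9 | 1-(2,6-dihydroxy-4-methoxyphenyl)ethanone | CC(=O)c1c(O)cc(OC)cc1O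
F2 | step 9 | 1-[2-hydroxy-4-methoxy-6-(methoxymethoxy)phenyl]ethanone | CC(=O)c1c(O)cc(OC)cc1OCOC
F3 | step 9 | (2E)-3-{2-[(2E)-3,7-dimethylocta-2,6-dien-1-yl]-4-methoxy-3-(methoxymethoxy)phenyl}-1-[2-hydroxy-4-methoxy-6-(methoxymethoxy)phenyl]prop-2-en-1-one | O=C(/C=C/c1ccc(OC)c(OCOC)c1C/C=C(\C)CCC=C(C)C)c1c(O)cc(OC)cc1OCOC
F4 | step 9 | racemic 2-{2-[(2E)-3,7-dimethylocta-2,6-dien-1-yl]-4-methoxy-3-(methoxymethoxy)phenyl}-7-methoxy-5-(methoxymethoxy)-2,3-dihydro-4H-chromen-4-one | COc1cc(OCOC)c2c(c1)OC(c1ccc(OC)c(OCOC)c1C/C=C(\C)CCC=C(C)C)CC2=O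
F5 | step 9 | (2R)-2-{2-[(2E)-3,7-dimethylocta-2,6-dien-1-yl]-4-methoxy-3-(methoxymethoxy)phenyl}-7-methoxy-5-(methoxymethoxy)-2,3-dihydro-4H-chromen-4-one | COc1cc(OCOC)c2c(c1)O[C@@H](c1ccc(OC)c(OCOC)c1C/C=C(\C)CCC=C(C)C)CC2=O
F6 | step 2 | tributyl[(2E)-3,7-dimethylocta-2,6-dien-1-yl]stannane | CCCC[Sn](CCCC)(CCCC)C/C=C(\C)CCC=C(C)C
F7 | step 5 | (1S)-2-chloro-1-{2-[(2E)-3,7-dimethylocta-2,6-dien-1-yl]-4-methoxy-3-(methoxymethoxy)phenyl}ethyl acetate | CC(=O)O[C@@H](c1ccc(OC)c(OCOC)c1C/C=C(\C)CCC=C(C)C)CCl
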